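The numbers in the tables stem from a simulated flask on assumed constants, noise included.

**Reading time.** We read each flask at 6.0 min, so a flask that gets its nucleophile late has, on average, had a shorter reaction before that reading. North has the charges of the alpha run, with everything together at the start, so we take it as the zero of our scale and count the other flasks down from it.

| flask | electrophile | nucleophile | free base | remark | time |
|---|---|---|---|---|---|
| alpha | 0.20 M | 0.18 M | 0.16 M | run made earlier |  |
| delta | 0.20 M | 0.18 M | 0.11 M | run made earlier |  |
| beta | 0.20 M | 0.18 M | 0.24 M | run made earlier |  |
| east | 0.20 M | 0.180 M | 0.160 M (fed, over 5.0 min) | all else is in the flask from the start; the feed brings no volume worth counting | 6.0 min |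
| south-east | 0.20 M | 0.180 M (fed, over 80 s) | 0.160 M | all else is in the flask from the start; the feed brings no volume worth counting | 6.0 min |
| north | 0.20 M | 0.180 M | 0.160 M | everything together at the start | 6.0 min |
| south-west | 0.20 M | 0.180 M | 0.160 M (in portions, 3, over 5.0 min) | first portion at the start, last at 5.0 min | 6.0 min |
| north-west | 0.20 M | 0.180 M (fed, over 5.0 min) | 0.160 M | all else is in the flask from the start; the feed brings no volume worth counting | 6.0 min |

- alpha (time / min: over-reaction product / %, target / %): 0.500: 6, 16; 0.833: 6, 20; 1.50: 14, 23; 3.00: 28, 20; 6.00: 40, 16
- delta (time / min: over-reaction product / %, target / %): 1.33: 8, 29; 3.00: 18, 26; 4.00: 27, 24; 6.00: 33, 24; 8.00: 38, 23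
- beta (time / min: over-reaction product / %, target / %): 0.667: 6, 20; 2.00: 24, 18; 3.00: 35, 13; 5.00: 45, 10; 8.00: 59, 5

(each reading ± 1.5 percentage points)

1. the flask with the highest amount of over-reaction product, in percent of the electrophile charged ("all alike" if they lie within 1.5 percentage points) (east / south-east / north / south-west / north-west / all alike)
2. final over-reaction product, as a percentage of the electrophile charged, in east
3. final over-reaction product, as a percentage of the electrophile charged, in south-east
4. final over-reaction product, as a percentage of the electrophile charged, in north
5. final over-reaction product, as a percentage of the electrophile charged, in south-west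
6. final over-reaction product, as a percentage of the electrophile charged, in north-west

- the numbers in the tables scatter by 1.5 percentage points (one standard deviation)

**What matters.** Our reckoning needs an anchor, a lag and a slope. The anchor is the alpha reading of over-reaction product at 6.00 min, 40%, which carries one scatter, 1.5 percentage points, and enters the slope as well. The lag comes from the recipes: a steady feed (semi-batch operation) delivers its mean drop at its midpoint, so north-west lags by 2.50 min and south-east by 0.667 min. Their shortened reaction times stay within the alpha interval from 3.00 min to 6.00 min. The slope rests on two readings, so its error of 0.00707 min⁻¹ moves north-west by 1.8 points, more than the margin, but south-east by 0.47 points, less than the margin.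

**Late slope.** We call g the late slope: 0.0400 min⁻¹, the gain of over-reaction product between the last two alpha readings, as a fraction of the electrophile charged. Our reckoning puts north-west at 30.0% and south-east at 37.3%. Over-reaction product at 3.00 min reads 18% in delta, 28% in alpha and 35% in beta, rising with the free base charged, so we expect east and south-west, which dose free base, to stand below north, and we give them no figure.

**The flasks.** The forecast named north highest, with 41% there, 39% in south-east, above our figure, 34% in east, 34% in south-west and 30% in north-west, where “slow nucleophile feed delays target formation most”. The result puts north highest at 40.4%, with south-east at 38.0%, east at 34.1%, south-west at 32.4% and north-west at 28.4%. North-west ends with 53% of its electrophile, north with 43.2%.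

    electrophile + nucleophile → acid set free + target (k = 0.0530 L mol⁻¹ s⁻¹)
    free base + target → over-reaction product (k = 0.0600 L mol⁻¹ s⁻¹)
    acid set free → by-product carried off (k = 7.30 × 10⁻⁴ s⁻¹)
    acid set free + free base ⇌ salt of the base (K = 12.0 L mol⁻¹, k = 0.350 L mol⁻¹ s⁻¹)
    nucleophile + acid set free ⇌ protonated nucleophile, settled at all times (K = 100 L mol⁻¹)

**Slope applied.** North-west stands 12 points below north, and g times its lag gives 10 points. South-east stands 2.4 points below north, and g times its lag gives 2.7 points.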